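**Plan**

- Numbering used: indenone C1 (carbonyl), C2 (azulenyl), C3 (methyl), C3a, C4 (formyl), C7 (methyl), C7a. The formyl group is masked as a dioxolane, and the enone C1(=O)–C2=C3 is traced back to a 3-methoxy-1H-inden-1-ol (a vinylogous hemiketal).
- The five-membered ring is then cut at C1–C7a and at C2–C3 in one (3+2) annulation, giving a 2-acetylarylboronate and 3-(methoxyethynyl)guaiazulene.
- Enabling feature: on the benzo ring the aryl carbon C7a and the acetyl-derived carbon C3 are ortho to each other, a nucleophile/electrophile pair three atoms long. C1(=O)–C2 is a two-carbon unit at the oxidation level of an alkoxyalkyne, so an aryl-metal/alkyne/ketone annulation closes the five-membered ring across them.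
- Forward: the benzene ring (3-bromo-4-methylbenzaldehyde) and the azulene (guaiazulene) are bought. Ortho-lithiation/acetylation and Miyaura borylation give the aryl partner; C3 acylation and enol triflate elimination give the ynol ether. The five-membered ring of the indenone is the only ring made (step 6), and acid then unveils enone and aldehyde together (step 7).
- Stereochemistry: the target has no stereocentre. The one carbinol centre made in step 6 is racemic and is destroyed in step 7. The indenone–azulene axis is unspecified and is assumed to need no control.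

Key step: step 6

Remark: the aldehyde is carried as a dioxolane through all basic and metal-mediated steps, because a free ortho-acetylbenzaldehyde would close on itself by aldol reaction.

**Route**

Step 1
Reactants: 1 3-bromo-4-methylbenzaldehyde
Product: 2 2-(3-bromo-4-methylphenyl)-1,3-dioxolane
Conditions: ethylene glycol (3 equiv), TsOH·H2O (cat.), toluene, reflux, Dean–Stark trap
Reagents that add atoms: ethylene glycol, OCCO
Why: acid-catalysed acetalisation with azeotropic removal of water masks the aldehyde for the lithiation, borylation and annulation steps.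

Step 2
Reactants: 2 2-(3-bromo-4-methylphenyl)-1,3-dioxolane
Product: 5 1-[2-bromo-6-(1,3-dioxolan-2-yl)-3-methylphenyl]ethan-1-one, via aryllithium 3 (not isolated), via lithium hemiaminal alkoxide 4 (not isolated)
Conditions: LDA (1.1 equiv), THF, −78 °C, 1 h; MeC(O)N(OMe)Me (1.3 equiv), −78 to 0 °C; aq. NH4Cl
Reagents that add atoms: N-methoxy-N-methylacetamide, CC(=O)N(C)OC; lithium diisopropylamide, [Li]N(C(C)C)C(C)C (lithium, held by 3 and 4 only)
Why: directed ortho-metalation should remove the ring hydrogen flanked by bromine (inductive acidification) and the dioxolane (lithium coordination) without bromine–lithium exchange, −78 °C holds back loss of LiBr to an aryne, and the chelated tetrahedral adduct of the Weinreb ketone synthesis stops the acylation at the ketone.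

Step 3
Reactants: 5 1-[2-bromo-6-(1,3-dioxolan-2-yl)-3-methylphenyl]ethan-1-one
Product: 6 1-[6-(1,3-dioxolan-2-yl)-3-methyl-2-(4,4,5,5-tetramethyl-1,3,2-dioxaborolan-2-yl)phenyl]ethan-1-one
Conditions: B2pin2 (1.5 equiv), Pd(OAc)2 (3 mol %), SPhos (6 mol %), KOAc (3 equiv), 1,4-dioxane, 90 °C
Reagents that add atoms: bis(pinacolato)diboron, CC1(C)OB(OC1(C)C)B1OC(C)(C)C(C)(C)O1
Why: Miyaura borylation, in which the electron-rich biaryl phosphine should allow oxidative addition and transmetalation at the bromide flanked by acetyl and methyl, while acetate is too weak a base to enolise or arylate the ketone.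

Step 4
Reactants: 7 guaiazulene (7-isopropyl-1,4-dimethylazulene)
Product: 8 1-(5-isopropyl-3,8-dimethylazulen-1-yl)-2-methoxyethan-1-one
Conditions: MeOCH2COCl (1.2 equiv), SnCl4 (1.1 equiv), CH2Cl2, −20 to 0 °C; aq. NaHCO3
Reagents that add atoms: methoxyacetyl chloride, COCC(=O)Cl
Why: Friedel–Crafts acylation should go to C3, the only free position of the five-membered ring at which attack leaves a tropylium-type cation, and the acyl group deactivates the product against a second acylation.

Step 5
Reactants: 8 1-(5-isopropyl-3,8-dimethylazulen-1-yl)-2-methoxyethan-1-one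
Product: 11 1-(methoxyethynyl)-5-isopropyl-3,8-dimethylazulene, via lithium enolate 9 (not isolated), via enol triflate 10 (not isolated)
Conditions: LiN(SiMe3)2 (1.1 equiv), THF, −78 °C; PhNTf2 (1.1 equiv), −78 to 0 °C; then KOtBu (2.5 equiv), −78 °C to rt; basic alumina, product stored cold and used promptly
Reagents that add atoms: N-phenylbis(trifluoromethanesulfonimide), O=S(=O)(N(c1ccccc1)S(=O)(=O)C(F)(F)F)C(F)(F)F (triflyl group, held by 10 only); lithium bis(trimethylsilyl)amide, [Li]N([Si](C)(C)C)[Si](C)(C)C (lithium, held by 9 only)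
Why: the methoxy-chelated (Z)-enolate should be O-triflated and the vinyl hydrogen, anti to the triflate, removed by tert-butoxide in an anti elimination, the known route from α-alkoxy ketones to alkynyl ethers through their enol triflates; a methyl ether is chosen because it cannot fragment to a ketene by a retro-ene path.

Step 6
Reactants: 6 1-[6-(1,3-dioxolan-2-yl)-3-methyl-2-(4,4,5,5-tetramethyl-1,3,2-dioxaborolan-2-yl)phenyl]ethan-1-one (1.3 equiv); 11 1-(methoxyethynyl)-5-isopropyl-3,8-dimethylazulene
Product: 12 rac-7-(1,3-dioxolan-2-yl)-2-(5-isopropyl-3,8-dimethylazulen-1-yl)-3-methoxy-1,4-dimethyl-1H-inden-1-ol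
Conditions: [Rh(OH)(cod)]2 (3 mol %), K3PO4 (1 equiv), 1,4-dioxane/H2O (10:1), degassed, 50 °C; filtration through basic alumina, used directly
Reagents that add atoms: none
Why: Proposed new method: transmetalation of the boronate to the hydroxo complex of monovalent rhodium should give an arylrhodium ortho to the acetyl group, syn 1,2-insertion of the alkyne then puts the aryl on the methoxy-bearing carbon (the C1–C7a bond) and rhodium on the azulenyl-bearing carbon, and this alkenylrhodium adds to the neighbouring acetyl C=O (the C2–C3 bond) before water releases the indenol and returns Rh–OH; the closest known reaction type is the rhodium-catalysed (3+2) annulation of 2-acylarylboron reagents with dialkyl, diaryl and aryl–alkyl alkynes to 1H-inden-1-ols, and the new element is a 1-alkoxyalkyne as the two-carbon partner. The first bond is intermolecular, and the five-membered ring closes in the second event by a 5-exo-trig addition of the alkenyl–rhodium carbon to the ketone. The single new stereocentre, the tertiary carbinol, is formed racemic under the achiral catalyst and is erased in step 7, so nothing has to control it. The step needs regioselective insertion, and three features of 11 should secure it: the oxygen lone pair makes the oxygen-bearing alkyne carbon the electrophilic one that accepts the migrating aryl, that carbon is by far the less hindered one next to the peri-methylated azulenyl group, and rhodium prefers the carbon next to an aryl group as it does with aryl–alkyl alkynes. The step also needs the alkenylrhodium to cyclise and not stray: both ortho positions of the transferred aryl are substituted, which closes the 1,4-rhodium shift, the methoxy group lies anti to rhodium after syn insertion, which disfavours β-alkoxide loss, and the masked aldehyde offers no second carbonyl group.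

Step 7
Reactants: 12 rac-7-(1,3-dioxolan-2-yl)-2-(5-isopropyl-3,8-dimethylazulen-1-yl)-3-methoxy-1,4-dimethyl-1H-inden-1-ol
Product: 14 2-(5-isopropyl-3,8-dimethylazulen-1-yl)-3,7-dimethyl-1-oxo-1H-indene-4-carbaldehyde, via indenone dioxolane 13 (not isolated)
Conditions: 2 M aq. HCl/THF (1:4), 25 °C
Reagents that add atoms: water, O
Why: acid should open the vinylogous hemiketal (ionisation of the tertiary alcohol to a methoxy-stabilised cation, addition of water at C1 and loss of methanol, that is enol ether hydrolysis with β-elimination) to give the indenone before the slower acetal hydrolysis frees the aldehyde, and the azulene should survive because its nucleophilic C3 is substituted.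

**Compound list**

1 | 3-bromo-4-methylbenzaldehyde | Cc1ccc(C=O)cc1Br | starting material
2 | 2-(3-bromo-4-methylphenyl)-1,3-dioxolane | Cc1ccc(C2OCCO2)cc1Br | intermediate
3 | [2-bromo-6-(1,3-dioxolan-2-yl)-3-methylphenyl]lithium (not isolated) | [Li]c1c(C2OCCO2)ccc(C)c1Br | intermediate
4 | lithium 1-[2-bromo-6-(1,3-dioxolan-2-yl)-3-methylphenyl]-1-[methoxy(methyl)amino]ethan-1-olate, racemic (not isolated) | CON(C)C(C)(O[Li])c1c(C2OCCO2)ccc(C)c1Br | intermediate
5 | 1-[2-bromo-6-(1,3-dioxolan-2-yl)-3-methylphenyl]ethan-1-one | CC(=O)c1c(C2OCCO2)ccc(C)c1Br | intermediate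
6 | 1-[6-(1,3-dioxolan-2-yl)-3-methyl-2-(4,4,5,5-tetramethyl-1,3,2-dioxaborolan-2-yl)phenyl]ethan-1-one | CC(=O)c1c(C2OCCO2)ccc(C)c1B1OC(C)(C)C(C)(C)O1 | intermediate
7 | guaiazulene (7-isopropyl-1,4-dimethylazulene) | c1cc(C)c2cc(C(C)C)ccc(C)c1-2 | starting material
8 | 1-(5-isopropyl-3,8-dimethylazulen-1-yl)-2-methoxyethan-1-one | COCC(=O)c1cc(C)c2cc(C(C)C)ccc(C)c1-2 | intermediate
9 | lithium (Z)-1-(5-isopropyl-3,8-dimethylazulen-1-yl)-2-methoxyethen-1-olate (not isolated) | CO/C=C(\O[Li])c1cc(C)c2cc(C(C)C)ccc(C)c1-2 | intermediate
10 | (Z)-1-(5-isopropyl-3,8-dimethylazulen-1-yl)-2-methoxyethenyl trifluoromethanesulfonate (not isolated) | CO/C=C(\OS(=O)(=O)C(F)(F)F)c1cc(C)c2cc(C(C)C)ccc(C)c1-2 | intermediate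
11 | 1-(methoxyethynyl)-5-isopropyl-3,8-dimethylazulene [3-(methoxyethynyl)guaiazulene] | COC#Cc1cc(C)c2cc(C(C)C)ccc(C)c1-2 | intermediate
12 | rac-7-(1,3-dioxolan-2-yl)-2-(5-isopropyl-3,8-dimethylazulen-1-yl)-3-methoxy-1,4-dimethyl-1H-inden-1-ol | COC1=C(c2cc(C)c3cc(C(C)C)ccc(C)c2-3)C(C)(O)c2c(C4OCCO4)ccc(C)c21 | intermediate
13 | 4-(1,3-dioxolan-2-yl)-2-(5-isopropyl-3,8-dimethylazulen-1-yl)-3,7-dimethyl-1H-inden-1-one (not isolated) | CC1=C(c2cc(C)c3cc(C(C)C)ccc(C)c2-3)C(=O)c2c(C)ccc(C3OCCO3)c21 | intermediate
14 | 2-(5-isopropyl-3,8-dimethylazulen-1-yl)-3,7-dimethyl-1-oxo-1H-indene-4-carbaldehyde | CC1=C(c2cc(C)c3cc(C(C)C)ccc(C)c2-3)C(=O)c2c(C)ccc(C=O)c21 | target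

**Summary**

Total step count: 7. Longest linear sequence: 5 steps (steps 1, 2, 3, 6, 7); the azulene branch (steps 4, 5) joins at step 6.

**Steps most likely to fail**

1. Step 6 (proposed new method).
 - What may go wrong: insertion of the alkoxyalkyne with the reverse regiochemistry, protodeboronation of the doubly flanked arylboronate before transmetalation, or loss of methoxide from the alkenylrhodium in place of ring closure.
 - Fallback (known reaction types only), setting out from 11 and 5 and coming back at 13: palladium-catalysed hydrostannation of 11 (Bu3SnH, Pd(PPh3)4, THF, 0 °C; syn addition, tin on the oxygen-bearing carbon) should give tributyl[(E)-1-methoxy-2-(5-isopropyl-3,8-dimethylazulen-1-yl)ethenyl]stannane F1, an acyl anion equivalent. Stille coupling of F1 with bromide 5 (Pd(PPh3)4, CuI, CsF, DMF, 60 °C) should give 1-{2-(1,3-dioxolan-2-yl)-6-[(Z)-1-methoxy-2-(5-isopropyl-3,8-dimethylazulen-1-yl)ethenyl]-5-methylphenyl}ethan-1-one F2. Oxalic acid in wet THF at 0 °C should hydrolyse only the enol ether to 1-[2-acetyl-3-(1,3-dioxolan-2-yl)-6-methylphenyl]-2-(5-isopropyl-3,8-dimethylazulen-1-yl)ethan-1-one F3. K2CO3 in methanol should then close the ring by intramolecular aldol condensation through the more acidic azulenyl-flanked methylene to give 13, which the acid of step 7 converts to 14. In this fallback the two ring bonds are made one after the other.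

2. Step 5.
 - What may go wrong: deprotonation at the acidic C4 methyl group of the acylazulene (vinylogous to the ketone) in competition with enolisation and with removal of the vinyl hydrogen, and ionisation of the electron-rich enol triflate.
 - Fallback, setting out from 7 and coming back at 13, avoiding strong base on the acylazulene: guaiazulene 7 is iodinated at C3 (N-iodosuccinimide, CH2Cl2, 0 °C) to 1-iodo-5-isopropyl-3,8-dimethylazulene F4, used at once. Commercial ethoxyacetylene is lithiated (n-BuLi, THF, −78 °C) and transmetalated with ZnCl2 to chloro(ethoxyethynyl)zinc F5. Negishi coupling of F4 with F5 (Pd(PPh3)4, THF, 25 °C) should give 1-(ethoxyethynyl)-5-isopropyl-3,8-dimethylazulene F6. F6 takes the place of 11 in step 6 and should give rac-7-(1,3-dioxolan-2-yl)-3-ethoxy-2-(5-isopropyl-3,8-dimethylazulen-1-yl)-1,4-dimethyl-1H-inden-1-ol F7, which under the conditions of step 7 loses ethanol to give 13 and then 14.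

3. Step 2.
 - What may go wrong: proton transfer from the acetyl group of the amide to the flanked aryllithium in place of acyl transfer (returning 2), and loss of LiBr from the aryllithium on warming.
 - Fallback, setting out from 2 and coming back at 5: the aryllithium 3, made in the same way, is trapped at −78 °C with acetaldehyde, a small and fast carbonyl acceptor, to give rac-1-[2-bromo-6-(1,3-dioxolan-2-yl)-3-methylphenyl]ethan-1-ol F8. Dess–Martin oxidation (Dess–Martin periodinane, NaHCO3, CH2Cl2, 25 °C) should then give 5.

**Further compounds**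

F1 | step 6 | tributyl[(E)-1-methoxy-2-(5-isopropyl-3,8-dimethylazulen-1-yl)ethenyl]stannane | CCCC[Sn](CCCC)(CCCC)/C(OC)=C/c1cc(C)c2cc(C(C)C)ccc(C)c1-2
F2 | step 6 | 1-{2-(1,3-dioxolan-2-yl)-6-[(Z)-1-methoxy-2-(5-isopropyl-3,8-dimethylazulen-1-yl)ethenyl]-5-methylphenyl}ethan-1-one | CO\C(=C/c1cc(C)c2cc(C(C)C)ccc(C)c1-2)c1c(C)ccc(C2OCCO2)c1C(C)=O
F3 | step 6 | 1-[2-acetyl-3-(1,3-dioxolan-2-yl)-6-methylphenyl]-2-(5-isopropyl-3,8-dimethylazulen-1-yl)ethan-1-one | CC(=O)c1c(C2OCCO2)ccc(C)c1C(=O)Cc1cc(C)c2cc(C(C)C)ccc(C)c1-2
F4 | step 5 | 1-iodo-5-isopropyl-3,8-dimethylazulene (3-iodoguaiazulene) | Ic1cc(C)c2cc(C(C)C)ccc(C)c1-2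
F5 | step 5 | chloro(ethoxyethynyl)zinc | CCOC#C[Zn]Cl
F6 | step 5 | 1-(ethoxyethynyl)-5-isopropyl-3,8-dimethylazulene | CCOC#Cc1cc(C)c2cc(C(C)C)ccc(C)c1-2
F7 | step 5 | rac-7-(1,3-dioxolan-2-yl)-3-ethoxy-2-(5-isopropyl-3,8-dimethylazulen-1-yl)-1,4-dimethyl-1H-inden-1-ol | CCOC1=C(c2cc(C)c3cc(C(C)C)ccc(C)c2-3)C(C)(O)c2c(C4OCCO4)ccc(C)c21
F8 | step 2 | rac-1-[2-bromo-6-(1,3-dioxolan-2-yl)-3-methylphenyl]ethan-1-ol | CC(O)c1c(C2OCCO2)ccc(C)c1Br
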